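I cannot watch target being lost: a reading of target shows the making and the losing together. So I read the loss from over-reaction product, which climbs with target and stands higher in east, with more reagent, than in south.

common to all: starting material 0.77 M; free catalyst 7.7 mol%
- south: reagent 2.3 equiv; run made earlier
- east: reagent 3.1 equiv; run made earlier
- birch: reagent 2.50 equiv; time 5.0 min
- elm: reagent 3.80 equiv; time 5.0 min

| run | time / min | isomer of the product / % | starting material / % | catalyst intermediate B / % | over-reaction product / % | target / % |
|---|---|---|---|---|---|---|
| south | 0.667 | 0.1 | 88.2 | 3.8 | 0.2 | 5.7 |
| south | 1.33 | 0.3 | 76.4 | 5.7 | 0.8 | 16.7 |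
| south | 2.00 | 0.7 | 66.6 | 4.5 | 2.8 | 24.6 |
| south | 3.00 | 0.6 | 54.2 | 4.8 | 5.5 | 35.0 |
| south | 4.00 | 3.6 | 41.7 | 3.2 | 7.1 | 44.1 |
| east | 0.667 | 0 | 84.5 | 4.2 | 1.1 | 7.2 |
| east | 1.33 | 0.3 | 74.2 | 2.2 | 1.2 | 16.7 |
| east | 2.00 | 0 | 63.8 | 4.6 | 3.6 | 24.6 |
| east | 3.00 | 1.2 | 50.2 | 6.4 | 7.5 | 35.7 |
| east | 4.00 | 1.8 | 35.4 | 4.0 | 11.2 | 44.2 |

(readings scatter by 1 percentage point)

- which of these there is most of at the end, counted by the starting material in it, birch (over-reaction product / target / isomer of the product / catalyst intermediate B / starting material)
- which of these there is most of at the end, counted by the starting material in it, elm (over-reaction product / target / isomer of the product / catalyst intermediate B / starting material)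
- the largest of these amounts at the end, in percent of the starting material charged, birch
- the largest of these amounts at the end, in percent of the starting material charged, elm

Target climbs nearly straight from nothing, so I take its average over a run as half its last reading. I pool both runs, set the over-reaction product formed against that average, the time and the equivalents of reagent, and scale to the charge of elm. This gives 6.86 min, the lifetime of target against reagent, a pseudo-first-order lifetime with reagent taken at its charge.

For the minute after the last reading I start from the last target of east, as the nearest run to elm, and let starting material fall at the pace of east, by 15 percentage points, all of it counted as target; the lifetime takes 6.4 points of target, which is less. So I reckon target in elm at 52.5%, still rising. The same sum from south, with the lifetime scaled to the reagent of birch, gives birch 53.8%.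

The forecast names target for birch at 52% and target for elm at 50%, saying of elm “Target is still rising but is trimmed by over-reaction”; for elm its figure is lower than mine.

The flasks give target at 52.8% in birch and target at 52.5% in elm.

    reagent + free catalyst → catalyst intermediate A (k = 0.0910 L mol⁻¹ s⁻¹)
    starting material + catalyst intermediate A → catalyst intermediate B (k = 1.84 L mol⁻¹ s⁻¹)
    catalyst intermediate B → by-product + catalyst intermediate C (k = 0.0549 s⁻¹)
    catalyst intermediate C → free catalyst + target (k = 0.174 s⁻¹)
    target + free catalyst ⇌ isomer of the product + free catalyst, rate k5*[free catalyst]*[target] forward; the back reaction follows from the equilibrium constant (K = 13.1, k = 0.0399 L mol⁻¹ s⁻¹)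
    reagent + target → over-reaction product (k = 9.36 × 10⁻⁴ L mol⁻¹ s⁻¹)
    free catalyst → spent catalyst (k = 1.42 × 10⁻⁴ s⁻¹)

At 2.28 min in elm, target is made 3.31 times faster than it is used up, each step taken net. The lifetime, set against the same average of the final target in elm, gives 19.1% of over-reaction product, and the flask holds 19.8%. Left standing, elm has 0% of starting material and 37.8% of target at 12 min, with reagent going from 56.8% to 47.3% of its charge by 50.0 min. Divided by the mean of those two shares, the lifetime becomes 13.2 min, and the target reckoned for elm at 50.0 min is 2.12%, where the flask holds 1.69%.

(The data stem from a simulated flask on assumed constants, noise included.)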